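## Structural features

Entonaemin A is a 5,6,7,8-tetrahydro-1H-isochromen-8-one. Ring A (C4a, C5, C6, C7, C8, C8a) is a cyclohex-2-enone and ring B (C1, O2, C3, C4, C4a, C8a) a 2H-pyran; they share the tetrasubstituted C4a=C8a double bond. The enol ether O2–C3=C4 is conjugated through C4a=C8a with the C8 ketone, so the bicycle is a push–pull dienone. C3 carries an (E)-3-hydroxyprop-1-enyl arm, and C1 and C5 are methylenes. The only stereocentres, C6 (R, secondary, esterified by orsellinic acid) and C7 (R, tertiary alcohol with the methyl group, α to C8), are adjacent and their oxygens are cis. Fragile points are the dienol ether (hydration in aqueous acid), the C6 acyloxy group (β to the vinylogously acidic C5–H, so base can eliminate it), the tertiary α-ketol, the allylic alcohol and the oxidisable resorcinol. The real difficulty is to build the C4a=C8a alkene, with four different carbon substituents, next to the cis-diol without touching either stereocentre, and then to close ring B 6-endo. The key step exploits that the sp3 half of ring A, C5–C6–C7–C8, holds both stereocentres and ends in the ketone carbon (a cyclobutanone once C5 is tied to C8), while the sp2 half C4a=C8a is an alkyne; zerovalent nickel inserts the alkyne into the C8–C5 bond.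

## Logic of the disconnections

**29 from 28.** Only O–Si bonds are cut (two aryl, one allylic). All three are fluoride-labile, so one buffered fluoride treatment ends the synthesis. The demand is that the fluoride is not basic enough to eliminate the C6 acyloxy group.

**28 from 23 and 26 (through 27).** The acyl–O6 bond is cut. This separates the arene from the core and leaves a diol whose secondary O6 is far more reactive than the tertiary O7. The demand is an acylating agent strong enough for a 2,6-disubstituted benzoate under conditions that are not basic.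

**23 from 22.** The O2–C3 bond is cut, which opens ring B to a hydroxy-enynone. The forward step is a 6-endo addition of O1–H to the alkyne; C3 is the δ-carbon of the C8 ketone through C4a=C8a, so polarisation favours attack there. The demand is 6-endo over 5-exo.

**22 from 21.** The benzylic C–O bond at O1 and the two acetal C–O bonds are cut. Both protecting groups fall to acid, and this is done before ring B exists so that the dienol ether never meets acid. The demand is that the allylic silyl ether survives.

**21 from 17 and 20, and 17 from 16.** The sp–sp2 bond between the alkyne terminus (future C3) and the vinyl carbon is cut, then the C–Si bond of the capped alkyne. This gives a simple (E)-vinyl iodide and the ring A enyne. The demand is a tertiary amine base, since secondary amines would add to the ynenone.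

**16 from 10 and 15.** C8–C8a and C5–C4a are cut. This turns ring A into a cyclobutanone that carries both stereocentres and a silyl-capped diyne, with full atom economy. The demands are: reaction at the ether-bearing alkyne only, C8 bonding to the carbon that carries the CH2O group, migration of the methylene and not the quaternary carbon, and reductive elimination faster than β-alkoxide loss.

**15 from 12 and 14, 12 from 11, 14 from 13.** The sp–sp bond of the diyne is cut (Cadiot–Chodkiewicz); ether formation and bromination of the two terminal alkynes precede it.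

**10 from 9, 9 from 8, 8 from 7.** These are functional-group changes only: the ketone is unmasked last, because a free 3-hydroxycyclobutanone would open by retro-aldol; the acetonide is made on the dithioketal; the silyl ether on O6 is removed by fluoride.

**7 from 5 (through 6).** The C8–C5 bond of the four-membered ring is cut, giving a dithiane carbanion at C8 and a primary sulfonate at C5. Two points of design matter here:
- The carbon that becomes C5 is C4 of the branched erythronate chain; the sugar has no C5 apart from the C-methyl group.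
- A dithiane anion with an acetal oxygen on the neighbouring carbon would be expected to eliminate to the ketene dithioacetal. The tertiary hydroxyl is therefore left free and carried as its lithium alkoxide, which cannot leave, and O6 is blocked by a silyl group that does not migrate.
- A tosylate is used rather than an iodide, which would undergo lithium–iodine exchange and attack by the neighbouring sulfur.

**5 from 4, 4 from 3, 3 from 2, 2 from 1.** Sulfonylation of the primary hydroxyl, dithioacetal formation from the lactol, half-reduction of the lactone and selective silylation of the secondary hydroxyl lead back to the chiral-pool lactone. The lactone maps as C1→C8, C2→C7, C3→C6, C4→C5.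

**20 from 18 from 11 (through 19); 26 from 24 (through 25).** The vinyl iodide comes from the propargyl silyl ether by hydrozirconation and iodination. The protected acid comes from persilylation and hydrolysis of the silyl ester.

## Other disconnections considered

**Alternative 1:** The cut is the acyl–O6 bond together with the C2–C7 bond of the future arene, so the orsellinate is replaced by a masked tetraketide.
- Forward step: heating 6-(2,4-dioxopentyl)-2,2-dimethyl-4H-1,3-dioxin-4-one A2 with the core diol A3 would release acetone and the acylketene A4. Trapping at O6 would give the 3,5,7-trioxooctanoate A5, and aldol closure with dehydration would give the primary silyl ether of the target, A1.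
- In favour: a slim ketene should acylate the congested O6 more easily than a 2,6-disubstituted aroyl chloride, and no phenol protection is needed. On this point it is the better of the two, and it is kept as the fallback for step 20.
- Against: it solves only the periphery. A3 still needs rings A and B and both stereocentres from a route such as the present one. The aldol aromatisation needs base while the C6 acyloxy group sits β to the acidic C5–H, and A2 needs its own preparation.
- Comparison: on structure it does not compete with the chosen key step, because it builds no part of rings A and B. On mechanism it replaces an acylation with a pericyclic release and a polar cyclisation. On step economy it is at best equal (preparation of A2, two operations and desilylation against steps 19 to 21).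

**Alternative 2:** The cut is C4a–C8a and O2–C1.
- Forward step: zerovalent palladium would insert into the C4a–I bond of the (Z)-β-iodoenone A7 and add 6-exo to the internal carbon of the vinyl ketone. β-Hydride elimination would give the 1-oxatriene A8, which would close O2–C1 by 6π electrocyclisation to A6.
- In favour: both rings form in one operation. Ring B regiochemistry is fixed by the pericyclic step, which is better than step 18. No alkyl–metal sits β to O6, which is better than the nickel step. The side chain is already in place, so fewer steps follow the key step.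
- Against: the carbopalladation must deliver carbon to the α-carbon of an enone, against the usual β-selectivity, with 7-endo closure as competitor. A7 is a polymerisable vinyl ketone with a stereodefined iodoalkene, and it needs the C5–C4a bond made by substitution at the oxygen-flanked C5. A8 could isomerise before it cyclises.
- Comparison: both plans take the stereocentres from the same acetonide diol (equal). The chosen plan makes two skeletal bonds from a compact four-carbon and two-carbon pair but then needs six more steps; Alternative 2 moves that effort before the key step and would probably be longer overall.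

**Alternative 3:** The cut is C7–C8.
- Forward step: a chiral triazolium-derived carbene would convert the C8 aldehyde of the keto-aldehyde A10 into an acyl-anion equivalent. This would add to the methyl ketone, closing ring A and creating the C7 tertiary alcohol of A9.
- In favour: it delivers the α-ketol directly, uses no metal, and has O6 and O7 already differentiated. On protecting-group economy it is better than the chosen plan, since no acetonide hydrolysis is needed.
- Against: C7 is created in the key step and must come out cis to O6, which depends on the match of catalyst and the resident centre. C6–H is α to the ketone and may epimerise under the basic conditions. The aldehyde is a vinylogous formate and should add the carbene slowly. The sensitive dienol ether must be carried through the whole preparation of A10.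
- Comparison: on structure the chosen plan creates no stereocentre, because both come from 1, which is the safer position. On mechanism Alternative 3 avoids the β-alkoxide question of the nickel step. On step economy the two are probably similar.

Key step: step 12

Assumption: the target is taken as the (6R,7R) isomer with O6 and O7 cis; ring numbering follows the isochromene skeleton (C1 to C8a) throughout.

## Route

Step 1
Reactants: 1 2-C-methyl-D-erythrono-1,4-lactone
Product: 2 (3R,4R)-4-[(tert-butyldiphenylsilyl)oxy]-3-hydroxy-3-methyloxolan-2-one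
Conditions: TBDPSCl (1.1 equiv), imidazole, DMAP (cat.), DMF, rt to 40 °C
Reagents that add atoms: tert-butyl(chloro)diphenylsilane, CC(C)(C)[Si](Cl)(c1ccccc1)c1ccccc1
Why: Silyl ether formation discriminates the secondary hydroxyl from the hindered tertiary α-hydroxyl; the bulky group is chosen because it resists migration to a neighbouring alkoxide in step 5.

Step 2
Reactants: 2 (3R,4R)-4-[(tert-butyldiphenylsilyl)oxy]-3-hydroxy-3-methyloxolan-2-one
Product: 3 (3R,4R)-4-[(tert-butyldiphenylsilyl)oxy]-3-methyloxolane-2,3-diol (lactol, both anomers)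
Conditions: iBu2AlH (2.2 equiv), CH2Cl2, −78 °C; aq. potassium sodium tartrate
Reagents that add atoms: none
Why: Half-reduction of a γ-lactone; the first equivalent forms the aluminium alkoxide of the tertiary hydroxyl and the tetrahedral intermediate holds until work-up, so over-reduction should not occur.

Step 3
Reactants: 3 (3R,4R)-4-[(tert-butyldiphenylsilyl)oxy]-3-methyloxolane-2,3-diol
Product: 4 (2R,3R)-2-[(tert-butyldiphenylsilyl)oxy]-3-(1,3-dithian-2-yl)butane-1,3-diol
Conditions: HS(CH2)3SH (1.3 equiv), BF3·OEt2 (1.2 equiv), CH2Cl2, −20 to 0 °C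
Reagents that add atoms: propane-1,3-dithiol, SCCCS
Why: Lewis-acid dithioacetalisation of the lactol through its open-chain thionium ion; the silyl ether is stable and the primary hydroxyl is set free.

Step 4
Reactants: 4 (2R,3R)-2-[(tert-butyldiphenylsilyl)oxy]-3-(1,3-dithian-2-yl)butane-1,3-diol
Product: 5 (2R,3R)-2-[(tert-butyldiphenylsilyl)oxy]-3-(1,3-dithian-2-yl)-3-hydroxybutyl 4-methylbenzenesulfonate
Conditions: TsCl (1.2 equiv), pyridine, CH2Cl2, 0 °C
Reagents that add atoms: 4-methylbenzenesulfonyl chloride, Cc1ccc(cc1)S(Cl)(=O)=O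
Why: Sulfonylation is selective for the primary over the tertiary hydroxyl; the tosylate is preferred to an iodide, which would exchange with butyllithium and be attacked by the dithiane sulfur.

Step 5
Reactants: 5 (2R,3R)-2-[(tert-butyldiphenylsilyl)oxy]-3-(1,3-dithian-2-yl)-3-hydroxybutyl 4-methylbenzenesulfonate
Product: 7 (1R,2R)-2-[(tert-butyldiphenylsilyl)oxy]-1-methyl-5,9-dithiaspiro[3.5]nonan-1-ol, via dilithio dianion 6 (not isolated)
Conditions: n-BuLi (2.3 equiv), THF, −78 to −10 °C; then H2O
Reagents that add atoms: none
Why: Intramolecular Corey–Seebach alkylation (4-exo-tet): the first equivalent gives the tertiary lithium alkoxide, which cannot act as a leaving group and so blocks elimination to a ketene dithioacetal, and the second lithiates the dithiane, which displaces the tosylate; no stereocentre is made or touched.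

Step 6
Reactants: 7 (1R,2R)-2-[(tert-butyldiphenylsilyl)oxy]-1-methyl-5,9-dithiaspiro[3.5]nonan-1-ol
Product: 8 (1R,2R)-1-methyl-5,9-dithiaspiro[3.5]nonane-1,2-diol
Conditions: Bu4NF (1.5 equiv), THF, rt
Reagents that add atoms: none
Why: Fluoride cleavage of the silyl ether; the dithioketal keeps the carbonyl masked, so the free diol cannot open by retro-aldol.

Step 7
Reactants: 8 (1R,2R)-1-methyl-5,9-dithiaspiro[3.5]nonane-1,2-diol
Product: 9 (1R,5R)-3,3,5-trimethyl-2,4-dioxabicyclo[3.2.0]heptan-6-one propane-1,3-diyl dithioketal
Conditions: Me2C(OMe)2, PPTS (cat.), acetone, rt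
Reagents that add atoms: 2,2-dimethoxypropane, COC(C)(C)OC
Why: Acetal exchange on a cis-1,2-diol gives the cis-fused dioxolane; only the cis isomer can close this ring, which also checks the relative configuration.

Step 8
Reactants: 9 (1R,5R)-3,3,5-trimethyl-2,4-dioxabicyclo[3.2.0]heptan-6-one propane-1,3-diyl dithioketal
Product: 10 (1R,5R)-3,3,5-trimethyl-2,4-dioxabicyclo[3.2.0]heptan-6-one
Conditions: Hg(ClO4)2, CaCO3, THF/H2O (5:1), 0 °C
Reagents that add atoms: water, O
Why: Metal-assisted dithioketal hydrolysis under carbonate buffer; neutral conditions are needed because the β-alkoxy cyclobutanone would eliminate with base and the acetonide would open with acid; the product is volatile and is concentrated cold.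

Step 9
Reactants: 11 propargyl alcohol
Product: 12 1-methoxy-4-[(prop-2-yn-1-yloxy)methyl]benzene
Conditions: NaH, PMBCl, Bu4NI (cat.), THF, 0 °C to rt
Reagents that add atoms: 4-methoxybenzyl chloride, COc1ccc(CCl)cc1
Why: Williamson ether synthesis on a primary alkoxide with a benzylic chloride.

Step 10
Reactants: 13 (triisopropylsilyl)acetylene
Product: 14 (bromoethynyl)tri(propan-2-yl)silane
Conditions: NBS, AgNO3 (cat.), acetone, rt
Reagents that add atoms: N-bromosuccinimide, BrN1C(=O)CCC1=O
Why: Silver-catalysed bromination of a terminal alkyne through the silver acetylide.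

Step 11
Reactants: 12 1-methoxy-4-[(prop-2-yn-1-yloxy)methyl]benzene; 14 (bromoethynyl)tri(propan-2-yl)silane
Product: 15 4-methoxybenzyl 5-(triisopropylsilyl)penta-2,4-diynyl ether
Conditions: CuCl (cat.), NH2OH·HCl, n-BuNH2, H2O/Et2O, 0 °C
Reagents that add atoms: none
Why: Cadiot–Chodkiewicz coupling of a terminal alkyne with a 1-bromoalkyne gives the unsymmetrical diyne; hydroxylamine keeps copper monovalent and suppresses homocoupling.

Step 12
Reactants: 10 (1R,5R)-3,3,5-trimethyl-2,4-dioxabicyclo[3.2.0]heptan-6-one; 15 4-methoxybenzyl 5-(triisopropylsilyl)penta-2,4-diynyl ether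
Product: 16 (3aR,7aR)-5-{[(4-methoxyphenyl)methoxy]methyl}-2,2,3a-trimethyl-6-{[tri(propan-2-yl)silyl]ethynyl}-7,7a-dihydro-1,3-benzodioxol-4(3aH)-one
Conditions: Ni(cod)2 (10 mol %), PCy3 (20 mol %), toluene, 100 °C; 10 (1.5 equiv), slow addition of 15
Reagents that add atoms: none
Why: Zerovalent nickel with PCy3 binds the cyclobutanone carbonyl and the ether-bearing alkyne of 15 and couples them oxidatively to a spiro oxanickelacyclopentene, with C8 joined to the alkyne carbon that carries the CH2O group (future C8a), because the carbon bearing the second alkyne is better placed on nickel, where conjugation stabilises the metal–carbon bond. Relief of four-ring strain then drives β-carbon elimination of the C8–C5 bond to a seven-membered nickelacycle, and C(sp3)–C(sp2) reductive elimination forms C5–C4a and returns the catalyst. The closest known reaction type is the nickel-catalysed intermolecular insertion of internal alkynes into cyclobutanones to give cyclohex-2-enones, and the behaviour of conjugated enynes with strained four-membered ketones supports the orientation. Ring A is closed as a formal [4+2] annulation (oxidative cyclisation, β-carbon elimination, reductive elimination) and not by an exo or endo attack. No stereocentre is created: C7 is quaternary and not involved, C6 is a spectator, and both come unchanged from 1. The step needs reaction at one alkyne only, which the bulky silyl cap on the other should secure, and the C8–C8a orientation, which conjugation should secure. It needs migration of the methylene C5 and not the quaternary C7, which sterics in the β-carbon elimination should secure. It also needs reductive elimination to outrun β-alkoxide and β-hydride loss from C5–Ni; the cis-fused acetonide holds the C6–O bond away from a syn-coplanar alignment with C5–Ni, and the bulky donor phosphine speeds reductive elimination.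

Step 13
Reactants: 16 (3aR,7aR)-5-{[(4-methoxyphenyl)methoxy]methyl}-2,2,3a-trimethyl-6-{[tri(propan-2-yl)silyl]ethynyl}-7,7a-dihydro-1,3-benzodioxol-4(3aH)-one
Product: 17 (3aR,7aR)-6-ethynyl-5-{[(4-methoxyphenyl)methoxy]methyl}-2,2,3a-trimethyl-7,7a-dihydro-1,3-benzodioxol-4(3aH)-one
Conditions: Bu4NF, AcOH (1:1), THF, 0 °C
Reagents that add atoms: none
Why: Fluoride cleaves the C(sp)–Si bond; the acetic acid buffer keeps the medium from deprotonating C5, which could expel the C6 oxygen.

Step 14
Reactants: 11 propargyl alcohol
Product: 18 tert-butyl(diphenyl)(prop-2-yn-1-yloxy)silane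
Conditions: TBDPSCl, imidazole, CH2Cl2, rt
Reagents that add atoms: tert-butyl(chloro)diphenylsilane, CC(C)(C)[Si](Cl)(c1ccccc1)c1ccccc1
Why: Standard silylation of a primary alcohol; this silyl group is chosen because it should survive the acid of step 17.

Step 15
Reactants: 18 tert-butyl(diphenyl)(prop-2-yn-1-yloxy)silane
Product: 20 (E)-tert-butyl[(3-iodoprop-2-en-1-yl)oxy]diphenylsilane, via alkenylzirconocene chloride 19 (not isolated)
Conditions: Cp2Zr(H)Cl, THF, rt; then I2, 0 °C
Reagents that add atoms: iodine, II
Why: Hydrozirconation adds Zr–H syn with zirconium at the terminal carbon, and iodinolysis proceeds with retention, so the (E)-vinyl iodide results.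

Step 16
Reactants: 17 (3aR,7aR)-6-ethynyl-5-{[(4-methoxyphenyl)methoxy]methyl}-2,2,3a-trimethyl-7,7a-dihydro-1,3-benzodioxol-4(3aH)-one; 20 (E)-tert-butyl[(3-iodoprop-2-en-1-yl)oxy]diphenylsilane
Product: 21 (3aR,7aR)-6-[(E)-5-[(tert-butyldiphenylsilyl)oxy]pent-3-en-1-yn-1-yl]-5-{[(4-methoxyphenyl)methoxy]methyl}-2,2,3a-trimethyl-7,7a-dihydro-1,3-benzodioxol-4(3aH)-one
Conditions: Pd(PPh3)2Cl2 (5 mol %), CuI (10 mol %), Et3N, THF, rt, degassed
Reagents that add atoms: none
Why: Sonogashira coupling of a terminal alkyne with a vinyl iodide retains the alkene geometry; a tertiary amine is used because a secondary amine would add to the ynenone.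

Step 17
Reactants: 21 (3aR,7aR)-6-[(E)-5-[(tert-butyldiphenylsilyl)oxy]pent-3-en-1-yn-1-yl]-5-{[(4-methoxyphenyl)methoxy]methyl}-2,2,3a-trimethyl-7,7a-dihydro-1,3-benzodioxol-4(3aH)-one
Product: 22 (5R,6R)-3-[(E)-5-[(tert-butyldiphenylsilyl)oxy]pent-3-en-1-yn-1-yl]-5,6-dihydroxy-2-(hydroxymethyl)-6-methylcyclohex-2-en-1-one
Conditions: TFA/CH2Cl2 (1:4), H2O (5 equiv), anisole, 0 °C to rt; aq. NaHCO3
Reagents that add atoms: none
Why: Acidolysis removes the 4-methoxybenzyl ether (the benzylic cation is trapped by anisole) and hydrolyses the acetonide in one operation, while the primary tert-butyldiphenylsilyl ether should hold; doing this before ring B exists keeps the dienol ether away from acid.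

Step 18
Reactants: 22 (5R,6R)-3-[(E)-5-[(tert-butyldiphenylsilyl)oxy]pent-3-en-1-yn-1-yl]-5,6-dihydroxy-2-(hydroxymethyl)-6-methylcyclohex-2-en-1-one
Product: 23 (6R,7R)-3-[(E)-3-[(tert-butyldiphenylsilyl)oxy]prop-1-en-1-yl]-6,7-dihydroxy-7-methyl-6,7-dihydro-1H-isochromen-8(5H)-one
Conditions: Ph3PAuNTf2 (5 mol %), THF, rt
Reagents that add atoms: none
Why: Gold-catalysed 6-endo-dig hydroalkoxylation: C3 is the δ-carbon of the C8 ketone through C4a=C8a and also carries the alkenyl group, so O1 should attack C3 and not C4; protodeauration gives C3=C4, and neither the C6 nor the C7 hydroxyl can reach the alkyne.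

Step 19
Reactants: 24 orsellinic acid
Product: 26 2,4-bis[(tert-butyldimethylsilyl)oxy]-6-methylbenzoic acid, via tris-silylated orsellinate 25 (not isolated)
Conditions: TBSCl (3.5 equiv), imidazole, DMF, rt; then AcOH/THF/H2O (3:1:1), rt
Reagents that add atoms: tert-butyl(chloro)dimethylsilane, CC(C)(C)[Si](C)(C)Cl
Why: Persilylation followed by selective hydrolysis of the silyl ester, which is far more labile than the aryl silyl ethers.

Step 20
Reactants: 23 (6R,7R)-3-[(E)-3-[(tert-butyldiphenylsilyl)oxy]prop-1-en-1-yl]-6,7-dihydroxy-7-methyl-6,7-dihydro-1H-isochromen-8(5H)-one; 26 2,4-bis[(tert-butyldimethylsilyl)oxy]-6-methylbenzoic acid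
Product: 28 (6R,7R)-3-[(E)-3-[(tert-butyldiphenylsilyl)oxy]prop-1-en-1-yl]-7-hydroxy-7-methyl-8-oxo-5,6,7,8-tetrahydro-1H-isochromen-6-yl 2,4-bis[(tert-butyldimethylsilyl)oxy]-6-methylbenzoate, via aroyl chloride 27 (not isolated)
Conditions: 26, 1-chloro-N,N,2-trimethylprop-1-en-1-amine, CH2Cl2, 0 °C to rt; then 23, Et3N, DMAP, CH2Cl2, 0 °C to rt
Reagents that add atoms: none
Why: The acid chloride is made under neutral conditions that spare the aryl silyl ethers, and DMAP-catalysed acylation takes place at the secondary O6 while the tertiary O7 is inert; the C6–O bond is not broken, so its configuration is kept.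

Step 21
Reactants: 28 (6R,7R)-3-[(E)-3-[(tert-butyldiphenylsilyl)oxy]prop-1-en-1-yl]-7-hydroxy-7-methyl-8-oxo-5,6,7,8-tetrahydro-1H-isochromen-6-yl 2,4-bis[(tert-butyldimethylsilyl)oxy]-6-methylbenzoate
Product: 29 entonaemin A
Conditions: Bu4NF, AcOH (1:1), THF, 0 °C to rt
Reagents that add atoms: none
Why: Buffered fluoride removes the two aryl silyl ethers and the primary silyl ether in one operation; the buffer is there to prevent base-induced loss of the C6 benzoate.

## Compound list

1 | 2-C-methyl-D-erythrono-1,4-lactone | O[C@@H]1COC(=O)[C@]1(C)O | starting material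
2 | (3R,4R)-4-[(tert-butyldiphenylsilyl)oxy]-3-hydroxy-3-methyloxolan-2-one | CC(C)(C)[Si](O[C@@H]1COC(=O)[C@]1(C)O)(c1ccccc1)c1ccccc1 | intermediate
3 | (3R,4R)-4-[(tert-butyldiphenylsilyl)oxy]-3-methyloxolane-2,3-diol (both anomers) | CC(C)(C)[Si](O[C@@H]1COC(O)[C@]1(C)O)(c1ccccc1)c1ccccc1 | intermediate
4 | (2R,3R)-2-[(tert-butyldiphenylsilyl)oxy]-3-(1,3-dithian-2-yl)butane-1,3-diol | OC[C@@H](O[Si](c1ccccc1)(c1ccccc1)C(C)(C)C)[C@@](C)(O)C1SCCCS1 | intermediate
5 | (2R,3R)-2-[(tert-butyldiphenylsilyl)oxy]-3-(1,3-dithian-2-yl)-3-hydroxybutyl 4-methylbenzenesulfonate | Cc1ccc(cc1)S(=O)(=O)OC[C@@H](O[Si](c1ccccc1)(c1ccccc1)C(C)(C)C)[C@@](C)(O)C1SCCCS1 | intermediate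
6 | dilithio dianion of 5 (tertiary lithium alkoxide, 2-lithio-1,3-dithiane) | Cc1ccc(cc1)S(=O)(=O)OC[C@@H](O[Si](c1ccccc1)(c1ccccc1)C(C)(C)C)[C@@](C)(O[Li])C1([Li])SCCCS1 | intermediate
7 | (1R,2R)-2-[(tert-butyldiphenylsilyl)oxy]-1-methyl-5,9-dithiaspiro[3.5]nonan-1-ol | C[C@@]1(O)[C@H](O[Si](c2ccccc2)(c2ccccc2)C(C)(C)C)CC13SCCCS3 | intermediate
8 | (1R,2R)-1-methyl-5,9-dithiaspiro[3.5]nonane-1,2-diol | C[C@@]1(O)[C@H](O)CC12SCCCS2 | intermediate
9 | (1R,5R)-3,3,5-trimethyl-2,4-dioxabicyclo[3.2.0]heptan-6-one propane-1,3-diyl dithioketal | CC1(C)O[C@@H]2CC3(SCCCS3)[C@]2(C)O1 | intermediate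
10 | (1R,5R)-3,3,5-trimethyl-2,4-dioxabicyclo[3.2.0]heptan-6-one (cis-2,3-(isopropylidenedioxy)-2-methylcyclobutanone) | CC3(C)O[C@@H]1CC(=O)[C@]1(C)O3 | intermediate
11 | propargyl alcohol | C#CCO | starting material
12 | 1-methoxy-4-[(prop-2-yn-1-yloxy)methyl]benzene | COc1ccc(COCC#C)cc1 | intermediate
13 | (triisopropylsilyl)acetylene | C#C[Si](C(C)C)(C(C)C)C(C)C | starting material
14 | (bromoethynyl)tri(propan-2-yl)silane | BrC#C[Si](C(C)C)(C(C)C)C(C)C | intermediate
15 | 4-methoxybenzyl 5-(triisopropylsilyl)penta-2,4-diynyl ether | COc1ccc(COCC#CC#C[Si](C(C)C)(C(C)C)C(C)C)cc1 | intermediate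
16 | (3aR,7aR)-5-{[(4-methoxyphenyl)methoxy]methyl}-2,2,3a-trimethyl-6-{[tri(propan-2-yl)silyl]ethynyl}-7,7a-dihydro-1,3-benzodioxol-4(3aH)-one | CC3(C)O[C@@H]1CC(C#C[Si](C(C)C)(C(C)C)C(C)C)=C(COCc2ccc(OC)cc2)C(=O)[C@]1(C)O3 | intermediate
17 | (3aR,7aR)-6-ethynyl-5-{[(4-methoxyphenyl)methoxy]methyl}-2,2,3a-trimethyl-7,7a-dihydro-1,3-benzodioxol-4(3aH)-one | CC3(C)O[C@@H]1CC(C#C)=C(COCc2ccc(OC)cc2)C(=O)[C@]1(C)O3 | intermediate
18 | tert-butyl(diphenyl)(prop-2-yn-1-yloxy)silane | C#CCO[Si](c1ccccc1)(c1ccccc1)C(C)(C)C | intermediate
19 | (E)-[3-[(tert-butyldiphenylsilyl)oxy]prop-1-en-1-yl]chloridozirconocene | Cl[Zr](/C=C/CO[Si](c1ccccc1)(c1ccccc1)C(C)(C)C)(C1C=CC=C1)C1C=CC=C1 | intermediate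
20 | (E)-tert-butyl[(3-iodoprop-2-en-1-yl)oxy]diphenylsilane | I/C=C/CO[Si](c1ccccc1)(c1ccccc1)C(C)(C)C | intermediate
21 | (3aR,7aR)-6-[(E)-5-[(tert-butyldiphenylsilyl)oxy]pent-3-en-1-yn-1-yl]-5-{[(4-methoxyphenyl)methoxy]methyl}-2,2,3a-trimethyl-7,7a-dihydro-1,3-benzodioxol-4(3aH)-one | CC3(C)O[C@@H]1CC(C#C/C=C/CO[Si](c4ccccc4)(c4ccccc4)C(C)(C)C)=C(COCc2ccc(OC)cc2)C(=O)[C@]1(C)O3 | intermediate
22 | (5R,6R)-3-[(E)-5-[(tert-butyldiphenylsilyl)oxy]pent-3-en-1-yn-1-yl]-5,6-dihydroxy-2-(hydroxymethyl)-6-methylcyclohex-2-en-1-one | O[C@@H]1CC(C#C/C=C/CO[Si](c2ccccc2)(c2ccccc2)C(C)(C)C)=C(CO)C(=O)[C@]1(C)O | intermediate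
23 | (6R,7R)-3-[(E)-3-[(tert-butyldiphenylsilyl)oxy]prop-1-en-1-yl]-6,7-dihydroxy-7-methyl-6,7-dihydro-1H-isochromen-8(5H)-one | O[C@@H]1CC2=C(COC(/C=C/CO[Si](c3ccccc3)(c3ccccc3)C(C)(C)C)=C2)C(=O)[C@]1(C)O | intermediate
24 | orsellinic acid | Cc1cc(O)cc(O)c1C(=O)O | starting material
25 | tert-butyldimethylsilyl 2,4-bis[(tert-butyldimethylsilyl)oxy]-6-methylbenzoate | Cc1cc(O[Si](C)(C)C(C)(C)C)cc(O[Si](C)(C)C(C)(C)C)c1C(=O)O[Si](C)(C)C(C)(C)C | intermediate
26 | 2,4-bis[(tert-butyldimethylsilyl)oxy]-6-methylbenzoic acid | Cc1cc(O[Si](C)(C)C(C)(C)C)cc(O[Si](C)(C)C(C)(C)C)c1C(=O)O | intermediate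
27 | 2,4-bis[(tert-butyldimethylsilyl)oxy]-6-methylbenzoyl chloride | Cc1cc(O[Si](C)(C)C(C)(C)C)cc(O[Si](C)(C)C(C)(C)C)c1C(Cl)=O | intermediate
28 | (6R,7R)-3-[(E)-3-[(tert-butyldiphenylsilyl)oxy]prop-1-en-1-yl]-7-hydroxy-7-methyl-8-oxo-5,6,7,8-tetrahydro-1H-isochromen-6-yl 2,4-bis[(tert-butyldimethylsilyl)oxy]-6-methylbenzoate | Cc1cc(O[Si](C)(C)C(C)(C)C)cc(O[Si](C)(C)C(C)(C)C)c1C(=O)O[C@@H]1CC2=C(COC(/C=C/CO[Si](c3ccccc3)(c3ccccc3)C(C)(C)C)=C2)C(=O)[C@]1(C)O | intermediate
29 | entonaemin A, (6R,7R)-7-hydroxy-3-[(E)-3-hydroxyprop-1-en-1-yl]-7-methyl-8-oxo-5,6,7,8-tetrahydro-1H-isochromen-6-yl 2,4-dihydroxy-6-methylbenzoate | Cc1cc(O)cc(O)c1C(=O)O[C@@H]1CC2=C(COC(/C=C/CO)=C2)C(=O)[C@]1(C)O | target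

## Step count and least certain steps

Total step count: 21. Longest linear sequence: 15 steps (steps 1 to 8, 12, 13, 16, 17, 18, 20, 21).

**Step 12 (key step).** Most likely to go wrong: the hindered α-quaternary ketone enters oxidative cyclisation slowly, so the diyne may be consumed by nickel-mediated oligomerisation or insert with the wrong orientation or at the silylated alkyne. The second concern is β-alkoxide loss from the C5–Ni intermediate. Fallback, setting out from 10 and 12 and coming back at 17:
- Sonogashira coupling of 12 with vinyl bromide would give the enyne 1-methoxy-4-[(pent-4-en-2-yn-1-yloxy)methyl]benzene F1. Conjugated enynes are an established partner class for nickel insertions into strained four-membered ketones, and the alkene directs C8 to the ether-bearing carbon.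
- The same nickel conditions with 10 would give the 6-vinyl enone F2.
- Lemieux–Johnson cleavage (OsO4 cat., NaIO4, 2,6-lutidine) of the terminal vinyl group, which is more electron-rich than the enone alkene, would give the 6-formyl enone F3.
- Ohira–Bestmann homologation (dimethyl (1-diazo-2-oxopropyl)phosphonate, K2CO3, MeOH, 0 °C) would give 17, so step 13 is not needed.
- This fallback changes the partner class and how the second alkyne is installed. It does not remove the β-alkoxide risk, which stays with any opening of the C8–C5 bond.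

**Step 5.** Most likely to go wrong: the second lithiation next to the alkoxide is slow, so butyllithium attacks the sulfonate, or the alkoxide closes an oxetane by O-alkylation. Fallback, setting out from 1 and coming back at 9 (steps 6 and 7 fall away):
- Acetonide formation on 1 would give 2,3-O-isopropylidene-2-C-methyl-D-erythrono-1,4-lactone F4.
- iBu2AlH would give the lactol F5.
- Propane-1,3-dithiol with BF3·OEt2 at low temperature would give the acetonide dithiane alcohol F6.
- TsCl would give the tosylate F7.
- t-BuLi in THF/HMPA at −78 °C would generate the monoanion, which would have to close the four-membered ring faster than it expels the acetal oxygen; the ring holds the two reacting carbons cis and close.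
- This trades the O-alkylation risk for the elimination risk.

**Step 18.** Most likely to go wrong: 5-exo-dig attack at C4 leading to an alkylidene dihydrofuran, because this closure is geometrically easy for a (Z)-enynol. Fallback, setting out from 22 and coming back at 23:
- Pyrrolidine in MeOH at 0 °C would add to C3, the δ-carbon of the ynenone (1,6-addition), giving the enaminone F10; regiochemistry is fixed by polarity alone.
- Mild acid (PPTS) would then let O1 replace the amine at C3 by addition–elimination and close ring B.

**Step 17.** Most likely to go wrong: loss of the allylic silyl ether in the acid, or premature closure of ring B followed by hydration of the new dienol ether. Fallback, setting out from 21 and coming back at 23: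
- DDQ (CH2Cl2/pH 7 buffer) would remove only the 4-methoxybenzyl group and give the alcohol F8.
- The gold catalyst of step 18 would close ring B to the bicyclic acetonide F9.
- Aqueous acetic acid at 40 °C would remove the acetonide.
- This costs one more step and exposes the dienol ether to weak acid only.

**Step 20.** Most likely to go wrong: slow acylation of a secondary alcohol next to a quaternary carbon by a 2,6-disubstituted aroyl chloride, with transfer of the ortho silyl group, and forcing conditions that trigger elimination across C5–C6. Fallback, setting out from 23 and coming back at 29: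
- Heating 23 with the diketo-dioxinone A2 in toluene would release acetone and an acylketene, which would acylate O6 to give the 3,5,7-trioxooctanoate F11.
- Mild base, then acid, would effect aldol closure and dehydration to the orsellinate F12 (entonaemin A tert-butyldiphenylsilyl ether).
- Bu4NF/AcOH would give 29.

## Further compounds

F1 | step 12 | 1-methoxy-4-[(pent-4-en-2-yn-1-yloxy)methyl]benzene | COc1ccc(COCC#CC=C)cc1
F2 | step 12 | (3aR,7aR)-6-ethenyl-5-{[(4-methoxyphenyl)methoxy]methyl}-2,2,3a-trimethyl-7,7a-dihydro-1,3-benzodioxol-4(3aH)-one | CC3(C)O[C@@H]1CC(C=C)=C(COCc2ccc(OC)cc2)C(=O)[C@]1(C)O3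
F3 | step 12 | (3aR,7aR)-6-formyl-5-{[(4-methoxyphenyl)methoxy]methyl}-2,2,3a-trimethyl-7,7a-dihydro-1,3-benzodioxol-4(3aH)-one | CC3(C)O[C@@H]1CC(C=O)=C(COCc2ccc(OC)cc2)C(=O)[C@]1(C)O3
F4 | step 5 | 2,3-O-isopropylidene-2-C-methyl-D-erythrono-1,4-lactone | CC1(C)O[C@@H]2COC(=O)[C@]2(C)O1
F5 | step 5 | 2,3-O-isopropylidene-2-C-methyl-D-erythrofuranose (both anomers) | CC1(C)O[C@@H]2COC(O)[C@]2(C)O1
F6 | step 5 | [(4R,5R)-5-(1,3-dithian-2-yl)-2,2,5-trimethyl-1,3-dioxolan-4-yl]methanol | OC[C@H]1OC(C)(C)O[C@@]1(C)C1SCCCS1
F7 | step 5 | [(4R,5R)-5-(1,3-dithian-2-yl)-2,2,5-trimethyl-1,3-dioxolan-4-yl]methyl 4-methylbenzenesulfonate | Cc1ccc(cc1)S(=O)(=O)OC[C@H]1OC(C)(C)O[C@@]1(C)C1SCCCS1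
F8 | step 17 | (3aR,7aR)-6-[(E)-5-[(tert-butyldiphenylsilyl)oxy]pent-3-en-1-yn-1-yl]-5-(hydroxymethyl)-2,2,3a-trimethyl-7,7a-dihydro-1,3-benzodioxol-4(3aH)-one | CC3(C)O[C@@H]1CC(C#C/C=C/CO[Si](c4ccccc4)(c4ccccc4)C(C)(C)C)=C(CO)C(=O)[C@]1(C)O3
F9 | step 17 | bicyclic core acetonide, primary tert-butyldiphenylsilyl ether | CC3(C)O[C@@H]1CC2=C(COC(/C=C/CO[Si](c4ccccc4)(c4ccccc4)C(C)(C)C)=C2)C(=O)[C@]1(C)O3
F10 | step 18 | (5R,6R)-3-[(3E)-5-[(tert-butyldiphenylsilyl)oxy]-2-(pyrrolidin-1-yl)penta-1,3-dien-1-yl]-5,6-dihydroxy-2-(hydroxymethyl)-6-methylcyclohex-2-en-1-one | O[C@@H]1CC(C=C(/C=C/CO[Si](c2ccccc2)(c2ccccc2)C(C)(C)C)N2CCCC2)=C(CO)C(=O)[C@]1(C)O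
F11 | step 20 | 3,5,7-trioxooctanoate of 23 at O6 | CC(=O)CC(=O)CC(=O)CC(=O)O[C@@H]1CC2=C(COC(/C=C/CO[Si](c3ccccc3)(c3ccccc3)C(C)(C)C)=C2)C(=O)[C@]1(C)O
F12 | step 20 | entonaemin A primary tert-butyldiphenylsilyl ether | Cc1cc(O)cc(O)c1C(=O)O[C@@H]1CC2=C(COC(/C=C/CO[Si](c3ccccc3)(c3ccccc3)C(C)(C)C)=C2)C(=O)[C@]1(C)O
A1 | alternative 1 | entonaemin A primary tert-butyldimethylsilyl ether | Cc1cc(O)cc(O)c1C(=O)O[C@@H]1CC2=C(COC(/C=C/CO[Si](C)(C)C(C)(C)C)=C2)C(=O)[C@]1(C)O
A2 | alternative 1 | 6-(2,4-dioxopentyl)-2,2-dimethyl-4H-1,3-dioxin-4-one | CC(=O)CC(=O)CC1=CC(=O)OC(C)(C)O1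
A3 | alternative 1 | core diol, primary tert-butyldimethylsilyl ether | O[C@@H]1CC2=C(COC(/C=C/CO[Si](C)(C)C(C)(C)C)=C2)C(=O)[C@]1(C)O
A4 | alternative 1 | 3,5,7-trioxoocta-1-en-1-one (acylketene) | CC(=O)CC(=O)CC(=O)C=C=O
A5 | alternative 1 | 3,5,7-trioxooctanoate of A3 at O6 | CC(=O)CC(=O)CC(=O)CC(=O)O[C@@H]1CC2=C(COC(/C=C/CO[Si](C)(C)C(C)(C)C)=C2)C(=O)[C@]1(C)O
A6 | alternative 2 | bicyclic core acetonide, primary tert-butyldimethylsilyl ether | CC3(C)O[C@@H]1CC2=C(COC(/C=C/CO[Si](C)(C)C(C)(C)C)=C2)C(=O)[C@]1(C)O3
A7 | alternative 2 | (Z)-β-iodoenone vinyl ketone, acetonide | C=CC(=O)[C@]1(C)OC(C)(C)O[C@@H]1C/C(I)=C/C(=O)/C=C/CO[Si](C)(C)C(C)(C)C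
A8 | alternative 2 | 1-oxatriene (ring A with exocyclic methylene and acylmethylidene) | C=C1C(=O)[C@]2(C)OC(C)(C)O[C@@H]2C/C1=C/C(=O)/C=C/CO[Si](C)(C)C(C)(C)C
A9 | alternative 3 | bicyclic core, O6 triethylsilyl and primary tert-butyldimethylsilyl ether | CC[Si](CC)(CC)O[C@@H]1CC2=C(COC(/C=C/CO[Si](C)(C)C(C)(C)C)=C2)C(=O)[C@]1(C)O
A10 | alternative 3 | 2H-pyran keto-aldehyde (C8 aldehyde on C8a, methyl ketone side chain on C4a) | O=CC1=C(C[C@@H](O[Si](CC)(CC)CC)C(C)=O)C=C(/C=C/CO[Si](C)(C)C(C)(C)C)OC1
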